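**Retrosynthetic overview**
1. Target ⇐ azide dealkylation of a 3-O-(neopentyl sulfate) diester; the 7-, 3'- and 4'-sulfates come from an SO3–amine complex (the chelated 5-OH stays free).
2. The pyranone C-ring is the only ring built (A and B rings are bought); it closes by debenzylation/cyclodehydration of a 2-(sulfooxy)-1,3-diaryl-1,3-diketone.
3. The C3–O–S bond is made before ring closure by a new sulfate-monoester transfer to the iodonium ylide of that diketone.
4. Diketone ⇐ crossed Claisen of tri-O-benzylphloroacetophenone with methyl 3,4-bis(benzyloxy)benzoate.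

**Assumptions**
- The target has no stereocentres (achiral), so "single enantiomer" needs no stereocontrol.
- The target SMILES is the free tetra-acid; it is handled as the tetrasodium salt and converted to the acid form by H+ ion exchange in the last step.

**Route**

Step 1
Reactants: 1 (2',4',6'-trihydroxyacetophenone), 2 (benzyl bromide)
Product: 3 (2',4',6'-tris(benzyloxy)acetophenone)
Conditions: BnBr (3.6 equiv), K2CO3 (5 equiv), TBAI (cat.), DMF, 80 °C
Reagents that add atoms: benzyl bromide (2), BrCc1ccccc1
Why: Williamson etherification; excess halide and heat also alkylate the chelated ortho-OH, and the acyl group suppresses C-benzylation.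

Step 2
Reactants: 4 (methyl 3,4-dihydroxybenzoate), 2 (benzyl bromide)
Product: 5 (methyl 3,4-bis(benzyloxy)benzoate)
Conditions: BnBr (2.3 equiv), K2CO3, DMF, 60 °C
Reagents that add atoms: benzyl bromide (2), BrCc1ccccc1
Why: Williamson etherification of both catechol hydroxyls, with the ester untouched.

Step 3
Reactants: 3 (2',4',6'-tris(benzyloxy)acetophenone), 5 (methyl 3,4-bis(benzyloxy)benzoate)
Product: 6 (1-[2,4,6-tris(benzyloxy)phenyl]-3-[3,4-bis(benzyloxy)phenyl]propane-1,3-dione)
Conditions: NaH (3 equiv), THF, reflux; then AcOH quench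
Reagents that add atoms: none (both partners are listed reactants; MeOH is lost)
Why: Crossed Claisen condensation of a methyl ketone enolate with a non-enolisable aryl ester, driven by deprotonation of the β-diketone; the di-ortho-substituted ketone carbonyl resists self-aldol.

Step 4
Reactants: 6 (protected 1,3-diketone), 7 ((diacetoxyiodo)benzene)
Product: 8 (phenyliodonium ylide of 6: 2-(phenyl-λ3-iodanylidene)-1-[2,4,6-tris(benzyloxy)phenyl]-3-[3,4-bis(benzyloxy)phenyl]propane-1,3-dione)
Conditions: PhI(OAc)2 (1.1 equiv), KOH (3 equiv), MeOH/CH2Cl2, −10 → 0 °C; used at once without storage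
Reagents that add atoms: (diacetoxyiodo)benzene (7), CC(=O)OI(OC(C)=O)c1ccccc1
Why: Known iodonium-ylide formation from 1,3-dicarbonyls with PhI(OAc)2 and base; under basic conditions iodine(III) goes only to the central carbon, so the electron-rich arenes are not touched.

Step 5
Reactants: 9 (neopentyl alcohol), 10 (chlorosulfonic acid)
Product: 11 (neopentyl hydrogen sulfate)
Conditions: ClSO3H (1.0 equiv), CH2Cl2, 0 °C; N2 sparge then vacuum to remove all HCl; used as a CH2Cl2 solution
Reagents that add atoms: chlorosulfonic acid (10), OS(=O)(=O)Cl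
Why: Standard O-sulfonation of a primary alcohol with chlorosulfonic acid; complete HCl removal matters because chloride would compete in Step 6.

Step 6
Reactants: 8 (iodonium ylide), 11 (neopentyl hydrogen sulfate)
Product: 12 (1-[2,4,6-tris(benzyloxy)phenyl]-3-[3,4-bis(benzyloxy)phenyl]-1,3-dioxopropan-2-yl neopentyl sulfate; racemic and enolisable at C2)
Conditions: 11 (1.15 equiv, HCl-free) added to 8, CH2Cl2, 4 Å MS, −40 → 0 °C; chromatograph to remove PhI
Reagents that add atoms: neopentyl hydrogen sulfate (11), CC(C)(C)COS(=O)(=O)O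
Why: Proposed new method: the strong acid 11 protonates the ylide to an α-(phenyliodonio)-1,3-diketone ion-paired with neopentyl sulfate, whose sulfate oxygen then displaces PhI (a hypernucleofuge) at the α-carbon to forge the C3–O–S bond as a neutral, protected sulfate diester; the closest known reactions are protonolysis of β-dicarbonyl iodonium ylides by HX (HCl, TsOH, RCO2H) and Koser-type α-tosyloxylation/α-phosphoryloxylation of ketones, and a sulfuric acid monoester has not been used as the transferred oxygen nucleophile.

Step 7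
Reactants: 12 (α-sulfooxy diketone)
Product: 13 (quercetin 3-O-(neopentyl sulfate): 2-(3,4-dihydroxyphenyl)-5,7-dihydroxy-4-oxo-4H-chromen-3-yl neopentyl sulfate)
Conditions: H2 (1 atm), Pd(OH)2/C, THF/EtOAc, rt; filter; then TsOH·H2O (0.2 equiv), AcOH, 50 °C
Reagents that add atoms: none
Why: Hydrogenolysis of the five aryl benzyl ethers (the neopentyl sulfate diester is inert to H2/Pd), then acid-catalysed hemiketalisation/dehydration as in the ring-closing stage of a Baker–Venkataraman flavone synthesis; the symmetric A-ring gives one regioisomer and the C2 stereocentre of 12 becomes sp2 C3.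

Step 8
Reactants: 13 (quercetin 3-O-(neopentyl sulfate)), 14 (sulfur trioxide–trimethylamine complex)
Product: 15 (quercetin 3-O-(neopentyl sulfate) 7,3',4'-tri-O-sulfate, isolated as the trisodium salt)
Conditions: SO3·NMe3 (12 equiv), Et3N, DMF, 55 °C; aq. NaHCO3; Sephadex LH-20
Reagents that add atoms: sulfur trioxide–trimethylamine (14), C[N+](C)(C)S(=O)(=O)[O-] (delivers SO3 three times)
Why: Phenol O-sulfation with an SO3–amine complex; the 5-OH is deactivated by its hydrogen bond to C4=O and stays free, and the 3-oxygen is already masked.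

Step 9
Reactants: 15 (tri-sulfate neopentyl diester)
Product: 16 (quercetin 3,7,3',4'-tetra-O-sulfate, the target)
Conditions: NaN3 (6 equiv), DMF, 70 °C; Sephadex G-10 (tetrasodium salt); then Dowex 50W (H+), H2O, 0 °C, lyophilise
Reagents that add atoms: none
Why: SN2 dealkylation of the neopentyl sulfate diester by azide (the known deprotection of neopentyl-protected aryl sulfates) releases the fourth sulfate monoester; cold H+ exchange gives the drawn acid form.

**Compound list**
1 | 2',4',6'-trihydroxyacetophenone | CC(=O)c1c(O)cc(O)cc1O | starting material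
2 | benzyl bromide | BrCc1ccccc1 | starting material
3 | 2',4',6'-tris(benzyloxy)acetophenone | CC(=O)c1c(OCc2ccccc2)cc(OCc2ccccc2)cc1OCc1ccccc1 | intermediate
4 | methyl 3,4-dihydroxybenzoate | COC(=O)c1ccc(O)c(O)c1 | starting material
5 | methyl 3,4-bis(benzyloxy)benzoate | COC(=O)c1ccc(OCc2ccccc2)c(OCc2ccccc2)c1 | intermediate
6 | 1-[2,4,6-tris(benzyloxy)phenyl]-3-[3,4-bis(benzyloxy)phenyl]propane-1,3-dione | O=C(CC(=O)c1ccc(OCc2ccccc2)c(OCc2ccccc2)c1)c1c(OCc2ccccc2)cc(OCc2ccccc2)cc1OCc1ccccc1 | intermediate
7 | (diacetoxyiodo)benzene | CC(=O)OI(OC(C)=O)c1ccccc1 | starting material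
8 | phenyliodonium ylide of 6 | O=C(c1ccc(OCc2ccccc2)c(OCc2ccccc2)c1)[C-]([I+]c1ccccc1)C(=O)c1c(OCc2ccccc2)cc(OCc2ccccc2)cc1OCc1ccccc1 | intermediate
9 | neopentyl alcohol (2,2-dimethylpropan-1-ol) | CC(C)(C)CO | starting material
10 | chlorosulfonic acid | OS(=O)(=O)Cl | starting material
11 | neopentyl hydrogen sulfate | CC(C)(C)COS(=O)(=O)O | intermediate
12 | 1-[2,4,6-tris(benzyloxy)phenyl]-3-[3,4-bis(benzyloxy)phenyl]-1,3-dioxopropan-2-yl neopentyl sulfate (racemic) | CC(C)(C)COS(=O)(=O)OC(C(=O)c1ccc(OCc2ccccc2)c(OCc2ccccc2)c1)C(=O)c1c(OCc2ccccc2)cc(OCc2ccccc2)cc1OCc1ccccc1 | intermediate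
13 | quercetin 3-O-(neopentyl sulfate) | CC(C)(C)COS(=O)(=O)Oc1c(-c2ccc(O)c(O)c2)oc2cc(O)cc(O)c2c1=O | intermediate
14 | sulfur trioxide–trimethylamine complex | C[N+](C)(C)S(=O)(=O)[O-] | starting material
15 | quercetin 3-O-(neopentyl sulfate) 7,3',4'-tri-O-sulfate (acid form shown; handled as trisodium salt) | CC(C)(C)COS(=O)(=O)Oc1c(-c2ccc(OS(=O)(=O)O)c(OS(=O)(=O)O)c2)oc2cc(OS(=O)(=O)O)cc(O)c2c1=O | intermediate
16 | quercetin 3,7,3',4'-tetra-O-sulfate (achiral) | O=c1c(OS(=O)(=O)O)c(-c2ccc(OS(=O)(=O)O)c(OS(=O)(=O)O)c2)oc2cc(OS(=O)(=O)O)cc(O)c12 | target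

**Step count**
Total steps: 9. Longest linear sequence: 7 (Steps 1, 3, 4, 6, 7, 8, 9).

**Three steps most likely to fail**
1. Step 6 (proposed new sulfate transfer). Risks are α-chloride or α-hydroxy products from traces of HCl or water, ylide decomposition, and attack by the ortho-benzyloxy oxygen. Fallback (known chemistry): α-hydroxylate diketone 6 with dimethyldioxirane, hydrogenolyse and cyclodehydrate to quercetin, then sulfate the 3-, 7-, 3'- and 4'-OH together with SO3·NMe3/K2CO3, which leaves the chelated 5-OH free.
2. Step 7 (debenzylation/cyclodehydration). The freed 2'-OH could displace the α-sulfate to give a 2-aroylcoumaran-3-one, or the sulfate could be lost. Fallback: close the ring before adding the C3 oxygen. Hydrogenolyse and cyclise 6 to luteolin, re-protect the phenols, hydroxylate C3 by the known LDA/B(OMe)3/H2O2 sequence, sulfate the 3-OH with neopentyl chlorosulfate, and debenzylate to rejoin at 13.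
3. Step 8 (tri-sulfation). The ortho-disulfate on the catechol may be incomplete, or the 5-OH may be over-sulfated under forcing conditions. Fallback: switch to protected sulfates. Install the 7-, 3'- and 4'-sulfates as neutral neopentyl diesters with neopentyl chlorosulfate/NaHMDS (3.1 equiv), purify on silica, then remove all four neopentyl groups with NaN3.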